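(The data were computed on assumed constants; scatter was added.)

After 6.00 h on Friday, 77.8% of the substrate was still there, and from that reading you get the clock of the substrate in this flask.

- Friday's: substrate 0.20 M; partner 0.60 M; catalyst 20 mM; the very flask that is asked about, followed so far
- flask: substrate 0.20 M; partner 0.600 M; catalyst 20 mM; time 3.0 d

Friday's run (percent of the substrate charged)

| time / h | product / % | crystals / % | substrate / % |
|---|---|---|---|
| 1.00 | 0.7 | 0 | 96.3 |
| 2.00 | 1.7 | 0.6 | 92.6 |
| 3.00 | 4.7 | 0 | 88.1 |
| 4.00 | 7.4 | 0 | 84.5 |
| 5.00 | 10.3 | 0.5 | 80.7 |
| 6.00 | 12.2 | 1.0 | 77.8 |

(each reading ± 0.5 percentage points)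

- how much product and crystals together there is at 3.0 d, in percent of the substrate charged
- concentration of product in solution at 3.0 d, in percent of saturation

- product is meant together with its crystals
- solid, in amounts per volume of the solution: crystals
- the earlier runs were read with a standard deviation of 0.5 percentage points

Call it the substrate half-life, 16.6 h: the time in which the substrate halves if it falls pseudo-first-order at the [catalyst] of the run. The reading at 3.00 h gives 16.4 h, so the readings of Friday's run show a steady pace. My own reckoning is this: 3.0 d at that half-life leaves 4.92% of the substrate, so I put product and crystals together below 95.1%, because on Friday the product lagged the substrate lost, 12.2% against 22.2%. The half-life gives me no figure for saturation.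

The forecast says 89% of product and crystals together and 100% of saturation, with the caution: “Unseen catalyst decay or reversibility could lower this further”.

The flask gives 93.0% of product and crystals together, which is less than my ceiling, and 106% of saturation, 5.7 points above the forecast. It has 5.79% of its substrate left, more than I reckoned.

    crystals ⇌ product, rate k1*(cs1 - [product]) while solid is left; crystals form when [product] > cs1 (solubility = 17.0 mM, k = 0.600 h⁻¹)
    partner + catalyst + intermediate → catalyst + product (k = 26.0 M⁻² h⁻¹)
    substrate + catalyst ⇌ catalyst + intermediate (K = 1.80, k = 2.20 M⁻¹ h⁻¹)

Now take the neighbouring flask, charged with 0.012 M of catalyst instead of 20 mM. If you stretch the half-life in inverse proportion to [catalyst], it becomes 27.6 h, so 3.0 d should leave 16.4% of the substrate and hold product and crystals together below 83.6%. That flask has 18% of its substrate left, more than reckoned, and gives 78.7% of product and crystals together.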